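The numbers in the tables stem from a simulated flask for an exercise; scatter was added.

Decide first to follow what is left and not what is made: the fraction of the charged G still standing as c_G + c_GX.

| setting | summer | winter | flask |
|---|---|---|---|
| G | 0.53 M | 0.36 M | 0.53 M |
| X | 5 equiv | 5 equiv | 5.00 equiv |
| remark | the very flask that is asked about, followed so far | run made earlier |  |
| time |  |  | 8.0 h |

summer run (percent of the G charged)

| time / min | GX / % | G / % |
|---|---|---|
| 20.0 | 80 | 9 |
| 40.0 | 72 | 9 |
| 60.0 | 75 | 7 |
| 80.0 | 69 | 8 |

winter run (percent of the G charged)

| time / h | GX / % | G / % |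
|---|---|---|
| 0.417 | 81 | 15 |
| 1.00 | 74 | 12 |
| 2.00 | 65 | 12 |
| 3.00 | 64 | 12 |

(each reading ± 1.5 percentage points)

- the best time, 8.0 h at the latest, for GX
- the amount of GX, in percent of the G charged, at that time

- the earlier runs were read with a standard deviation of 1.5 percentage points

In the summer run this fraction goes from 89.0% at 20.0 min to 77.0% at 80.0 min, so you reckon

λ = 0.145 h⁻¹

This is the pool's loss constant, the fall per hour in the logarithm of the fraction left, a pseudo-first-order constant with X at 5 equiv.

Next, ask how fast G and GX come to balance. In the winter run G starts 88 points above its last level and stands 3 points above it at 0.417 h. That gives a relaxation rate of 8.10 h⁻¹, and scaling with c_X, as I choose to, gives for summer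

r = 11.9 h⁻¹

If GX follows the pool times 1 − exp(−rt), its top lies at

t = ln(1 + r/λ)/r = 0.371 h

This is well inside the 8.0 h allowed. GX holds 89.6% of the pool at the last summer reading, so carrying the pool to that time gives a height of

78.4%

The weak link is r, which rests on that small winter difference against a scatter of 1.5 points. Double the difference, and r becomes 9.48 h⁻¹ and the top moves to 0.443 h, while the pool at the top loses about 1.04% of itself. So hold the height firmly and the time loosely.

The forecast says 0.28 h and 80%, earlier than my time, from “Balancing formation against loss”.

The flask gives 80.0% at 0.256 h, earlier than I reckoned. In this flask GX stands at 75.6% at 0.128 h and at 72.9% at 1.02 h, a span that holds my time.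

    G + X ⇌ GX (K = 4.00 M⁻¹, k = 0.120 M⁻¹ min⁻¹)
    G + 2 X → J (k = 0.00490 M⁻² min⁻¹)

Now start from this flask at its best time, where G and GX together hold 89.5%, and carry that forward with λ to 2.0 h:

69.5%

The neighbour read at that time holds 7.44% G and 64.3% GX, together 71.7%.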